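**Plan**

1. Retrosynthesis: take off the 1,10-epoxide oxygen (leaving E-C1=C10) and the C13 methylene, open the lactone at O6–C12, return the C8 ester and the C6–H to a β-hydroxy ketone plus an epoxy aldehyde, cut C7–C11 (enolate alkylation), then cut C8–C9 while restoring a C1–C6 bond.
2. Enabling feature: the (2Z,4Z)-diene C2=C3–C4=C5 held between C1 and C6 is a cyclohexa-1,3-diene that lacks its C1–C6 bond, and O6 and the C1=C10 alkene are 1,5-related across C8–C9 (δ,ε-unsaturated carbonyl, the oxy-Cope retron). The ten-membered ring is therefore the ring-expanded form of a trans-5,6-dialkenylcyclohexa-1,3-dien-5-ol.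
3. Forward: (S)-carvone is turned into that six-membered ring (C1–C6 with the C4 methyl, isopropenyl = C10/C9/C14 on C1, carbinol C6 carrying the Z-enol ether C7=C8–OPMB). An anionic oxy-Cope shift opens it to the ten-membered ring and the enolate is alkylated at C7 in the same flask.
4. Then: PMB removal, Evans–Tishchenko reduction with the side-chain epoxy aldehyde (sets C6, acylates O8) with lactone closure, α-methylenation, and epoxidation of C1=C10 last.
5. Stereochemistry: the carvone stereocentre (future C1) is the only source for the ring. It is relayed to C8 by the chair Cope transition state, to C7 by peripheral alkylation, and to C6 by the 1,3-anti hydride transfer. The 1,10-epoxide comes from Shi catalyst control on the E-alkene, and the side chain from Sharpless epoxidation of tiglyl alcohol.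

Key step: step 8

Remark on numbering: germacrane numbering is used in the text (ring C1–C10, C6 lactone carbinol, C7 ring-fusion CH, C8 acyloxy carbon, C11–C13 lactone arm, C14 methyl on C10, C15 methyl on C4).
Assumption: (S)-(+)-carvone, 4-methoxybenzyl alcohol, ethyl vinyl ether and (E)-2-methylbut-2-en-1-ol are taken as commercial; the side-chain epoxide in the target SMILES has cis methyl groups, so it is built from the E (tiglyl) alkene.

**Route**

Step 1
Reactants: 1 (S)-(+)-carvone
Product: 2 (1S,5S)-cis-carveol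
Conditions: NaBH4, CeCl3·7H2O, MeOH, 0 °C
Reagents that add atoms: none
Why: Luche 1,2-reduction of the enone; axial hydride delivery should give the cis alcohol, and this new carbinol centre is erased later when the ring diene is formed.

Step 2
Reactants: 2 (1S,5S)-cis-carveol
Product: 3 (1S,5S)-cis-carveyl pivalate
Conditions: PivCl, pyridine, DMAP (cat.), CH2Cl2, 0 → 25 °C
Reagents that add atoms: pivaloyl chloride, CC(C)(C)C(=O)Cl
Why: Standard acylation; the pivalate blocks this allylic position during the oxidation, survives the organometallic addition at −78 °C, and later serves as the allylic leaving group.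

Step 3
Reactants: 3 (1S,5S)-cis-carveyl pivalate
Product: 4 (1S,5S)-2-methyl-4-oxo-5-(prop-1-en-2-yl)cyclohex-2-en-1-yl pivalate
Conditions: CrO3, 3,5-dimethylpyrazole, CH2Cl2, −20 °C
Reagents that add atoms: chromium trioxide, O=[Cr](=O)=O
Why: Allylic oxidation of the only free ring allylic CH2 of a trisubstituted cyclohexene to the enone (the valencene-to-nootkatone type of oxidation, isopropenyl group as spectator); the non-basic conditions should leave the α-stereocentre (future C1) intact.

Step 4
Reactants: 5 4-methoxybenzyl alcohol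
Product: 6 4-methoxybenzyl vinyl ether
Conditions: ethyl vinyl ether (excess), Pd(OAc)2 (2 mol %), 1,10-phenanthroline, CH2Cl2, 25 °C
Reagents that add atoms: ethyl vinyl ether, C=COCC
Why: Palladium-catalysed transfer vinylation (transetherification) of an alcohol with a vinyl ether; no stereocentre is involved.

Step 5
Reactants: 6 4-methoxybenzyl vinyl ether
Product: 8 (Z)-1-bromo-2-[(4-methoxybenzyl)oxy]ethene, via 1,2-dibromoethyl 4-methoxybenzyl ether 7 (not isolated)
Conditions: Br2, CH2Cl2, −78 °C; then Et3N, −78 → 25 °C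
Reagents that add atoms: bromine, BrBr
Why: Bromine addition to the enol ether followed by amine-induced dehydrobromination, the known route to alkyl (Z)-2-bromovinyl ethers; the Z isomer should predominate as with the ethyl analogue, and the E isomer is removed by chromatography.

Step 6
Reactants: 4 (1S,5S)-2-methyl-4-oxo-5-(prop-1-en-2-yl)cyclohex-2-en-1-yl pivalate; 8 (Z)-1-bromo-2-[(4-methoxybenzyl)oxy]ethene
Product: 10 (1S,4S,5S)-4-hydroxy-4-{(Z)-2-[(4-methoxybenzyl)oxy]ethenyl}-2-methyl-5-(prop-1-en-2-yl)cyclohex-2-en-1-yl pivalate, via (Z)-2-[(4-methoxybenzyl)oxy]ethenyllithium 9 (not isolated)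
Conditions: 8, t-BuLi (2 equiv), Et2O, −78 °C; CeCl3 (anhydrous), THF, −78 °C; then 4, −78 °C; H2O
Reagents that add atoms: none
Why: Bromine–lithium exchange with retention of the Z geometry, transmetalation to the less basic organocerium reagent and 1,2-addition to the enone (the known use of 2-alkoxyvinyl metal reagents); attack anti to the adjacent isopropenyl group should set the carbinol centre with the two alkenyl groups trans, and the pivalate is not attacked at −78 °C.

Step 7
Reactants: 10 (1S,4S,5S)-4-hydroxy-4-{(Z)-2-[(4-methoxybenzyl)oxy]ethenyl}-2-methyl-5-(prop-1-en-2-yl)cyclohex-2-en-1-yl pivalate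
Product: 11 (1S,6S)-1-{(Z)-2-[(4-methoxybenzyl)oxy]ethenyl}-3-methyl-6-(prop-1-en-2-yl)cyclohexa-2,4-dien-1-ol
Conditions: Pd(PPh3)4 (5 mol %), Et3N, THF, 50 °C; base-washed glassware
Reagents that add atoms: none
Why: Tsuji–Trost-type palladium-catalysed 1,4-elimination of an allylic ester to a 1,3-diene; the π-allyl unit spans C3–C5 and β-hydride loss is possible only from C2, so only the cyclohexa-1,3-diene can form, and no stereocentre changes (the dienol is acid-sensitive and is used at once).

Step 8
Reactants: 11 (1S,6S)-1-{(Z)-2-[(4-methoxybenzyl)oxy]ethenyl}-3-methyl-6-(prop-1-en-2-yl)cyclohexa-2,4-dien-1-ol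
Product: 14 (2Z,4Z,6E,9R,10R)-9-[(4-methoxybenzyl)oxy]-10-(2-methoxy-2-oxoethyl)-3,7-dimethylcyclodeca-2,4,6-trien-1-one, via potassium alkoxide of the dienol 12 (not isolated), via ring-expanded potassium enolate 13 (not isolated)
Conditions: KH, THF (no crown ether), 0 → 25 °C; then BrCH2CO2Me, −78 → −40 °C; pH 7 buffer
Reagents that add atoms: methyl bromoacetate, COC(=O)CBr
Why: Deprotonation gives alkoxide 12, in which C6(O−)–C1 is the central bond of the 3-oxido-1,5-diene C8=C7–C6–C1–C10=C9; an anionic oxy-Cope [3,3]-sigmatropic shift, driven by enolate formation and by the doubly allylic C1–C6 bond, breaks C1–C6 and forms C8–C9, so the six-membered ring opens into the ten-membered ring (ring expansion by four atoms, with no macrocyclisation entropy to pay). The closest known reaction type is the anionic oxy-Cope ring expansion of trans-1,2-dialkenylcyclohexenols to cyclodecadienones, followed by C-alkylation of the regiodefined enolate as in tandem oxy-Cope/alkylation sequences. Both ring bonds (C1–C2 and C6–C5) are equatorial on the chair transition state, so C1=C10 should emerge E and the enolate should have O6 cis to C8, while C2=C3 and C4=C5 keep the Z geometry imposed by the six-membered ring. C8 is set by chirality transfer from C1/C6 through the chair: the Z-alkoxy group is axial, syn to the alkoxide and bridged by K+, which for the (1S,6S) substrate leads to 8R; C7 is set when bromoacetate attacks the K-chelated enolate 13 from the outer face, anti to C9, the inner face being covered by the ring, which leads to 7R. The step needs the chair pathway through the two exocyclic alkenes to beat the boat pathways through the ring diene (which would reclose six-membered rings), and needs the β-alkoxy enolate not to eliminate; the first is secured by the trans-diequatorial alkenyl groups and the unhindered CH2 terminus C9, the second by the chelate, which holds the C8–O bond in the enolate plane, and by alkylation at −78 °C.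

Step 9
Reactants: 14 (2Z,4Z,6E,9R,10R)-9-[(4-methoxybenzyl)oxy]-10-(2-methoxy-2-oxoethyl)-3,7-dimethylcyclodeca-2,4,6-trien-1-one
Product: 15 (2Z,4Z,6E,9R,10R)-9-hydroxy-10-(2-methoxy-2-oxoethyl)-3,7-dimethylcyclodeca-2,4,6-trien-1-one
Conditions: DDQ, CH2Cl2/pH 7 phosphate buffer, 0 °C
Reagents that add atoms: none
Why: Oxidative cleavage of the PMB ether under neutral conditions, which should avoid β-elimination and C7 epimerisation; the electron-poor trienone is not oxidised, and the γ-hydroxy ester is used at once (closure onto O8 would need a nearly eclipsed C7–C8 bond).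

Step 10
Reactants: 16 (E)-2-methylbut-2-en-1-ol
Product: 17 [(2R,3R)-2,3-dimethyloxiran-2-yl]methanol
Conditions: Ti(OiPr)4 (10 mol %), D-(−)-diisopropyl tartrate (12 mol %), t-BuOOH, 4 Å molecular sieves, CH2Cl2, −20 °C
Reagents that add atoms: tert-butyl hydroperoxide, CC(C)(C)OO
Why: Sharpless asymmetric epoxidation of an E-trisubstituted allylic alcohol; the D-(−)-tartrate should deliver oxygen to the face that gives the (2R,3R) epoxy alcohol, the enantiomer of the (2S,3S) product expected from L-(+)-tartrate.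

Step 11
Reactants: 17 [(2R,3R)-2,3-dimethyloxiran-2-yl]methanol
Product: 18 (2S,3R)-2,3-dimethyloxirane-2-carbaldehyde
Conditions: TEMPO (10 mol %), PhI(OAc)2, CH2Cl2, 25 °C; used as a solution
Reagents that add atoms: none
Why: TEMPO/PhI(OAc)2 oxidation of a primary epoxy alcohol to the aldehyde; the α-carbon is quaternary, so no stereocentre can epimerise.

Step 12
Reactants: 15 (2Z,4Z,6E,9R,10R)-9-hydroxy-10-(2-methoxy-2-oxoethyl)-3,7-dimethylcyclodeca-2,4,6-trien-1-one; 18 (2S,3R)-2,3-dimethyloxirane-2-carbaldehyde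
Product: 20 (6R,7R,8R)-8-[(2S,3R)-2,3-dimethyloxirane-2-carbonyloxy]germacra-1(10)E,2Z,4Z-trien-12,6-olide, via hydroxy ester 19 (not isolated)
Conditions: 18 (4 equiv), SmI2 (0.3 equiv), THF, −10 °C, then 25 °C
Reagents that add atoms: none
Why: Evans–Tishchenko reduction: the samarium-bound hemiacetal of 18 on O8 transfers hydride to C6 through a chair six-membered transition state, which should give the 1,3-anti (6R) alcohol and leave O8 carrying the side-chain ester, and the freed O6 alkoxide then closes the trans-fused γ-lactone onto the methyl ester.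

Step 13
Reactants: 20 (6R,7R,8R)-8-[(2S,3R)-2,3-dimethyloxirane-2-carbonyloxy]germacra-1(10)E,2Z,4Z-trien-12,6-olide
Product: 23 (6R,7R,8R)-8-[(2S,3R)-2,3-dimethyloxirane-2-carbonyloxy]germacra-1(10)E,2Z,4Z,11(13)-tetraen-12,6-olide, via Mannich base 21 (not isolated), via trimethylammonium iodide 22 (not isolated)
Conditions: LDA (1.1 equiv), THF, −78 °C; CH2=NMe2+ I−, −78 → 0 °C; then MeI, CH2Cl2/MeOH, 25 °C; then aq NaHCO3, EtOAc, 25 °C
Reagents that add atoms: dimethylmethyleneammonium iodide (Eschenmoser's salt), C=[N+](C)C.[I-]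
Why: Eschenmoser α-methylenation (lactone enolate Mannich reaction, N-methylation, elimination of trimethylamine); the lactone CH2 is the only enolisable position because the side-chain ester has a quaternary α-carbon, and the C11 centre formed in 21 is removed again.

Step 14
Reactants: 23 (6R,7R,8R)-8-[(2S,3R)-2,3-dimethyloxirane-2-carbonyloxy]germacra-1(10)E,2Z,4Z,11(13)-tetraen-12,6-olide
Product: 24 target, (1R,6R,7R,8R,10R)-1,10-epoxy-8-[(2S,3R)-2,3-dimethyloxirane-2-carbonyloxy]germacra-2Z,4Z,11(13)-trien-12,6-olide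
Conditions: D-fructose-derived Shi ketone (0.3 equiv), KHSO5 (as 2KHSO5·KHSO4·K2SO4), K2CO3, Bu4NHSO4 (cat.), MeCN/CH2(OMe)2/aq Na2B4O7–Na2EDTA, 0 °C
Reagents that add atoms: potassium peroxymonosulfate, [K+].OOS(=O)(=O)[O-]
Why: Shi asymmetric epoxidation by the chiral dioxirane; the E-trisubstituted C1=C10 is the most electron-rich alkene and the only one that fits the spiro transition state (C2=C3 and C4=C5 are Z, C4=C5 is also deactivated by the allylic lactone oxygen, the methylene lactone is electron-poor), and catalyst control on an E-alkene should give the (1R,10R) epoxide.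

**Compound list**

1 | (S)-(+)-carvone | CC1=CC[C@@H](CC1=O)C(C)=C | starting material
2 | (1S,5S)-cis-carveol | CC1=CC[C@@H](C[C@@H]1O)C(C)=C | intermediate
3 | (1S,5S)-cis-carveyl pivalate | CC1=CC[C@@H](C[C@@H]1OC(=O)C(C)(C)C)C(C)=C | intermediate
4 | (1S,5S)-2-methyl-4-oxo-5-(prop-1-en-2-yl)cyclohex-2-en-1-yl pivalate | CC1=CC(=O)[C@@H](C[C@@H]1OC(=O)C(C)(C)C)C(C)=C | intermediate
5 | 4-methoxybenzyl alcohol | COc1ccc(CO)cc1 | starting material
6 | 4-methoxybenzyl vinyl ether | COc1ccc(COC=C)cc1 | intermediate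
7 | 1,2-dibromoethyl 4-methoxybenzyl ether (not isolated) | COc1ccc(COC(Br)CBr)cc1 | intermediate
8 | (Z)-1-bromo-2-[(4-methoxybenzyl)oxy]ethene | COc1ccc(CO/C=C\Br)cc1 | intermediate
9 | (Z)-2-[(4-methoxybenzyl)oxy]ethenyllithium (not isolated) | COc1ccc(CO/C=C\[Li])cc1 | intermediate
10 | (1S,4S,5S)-4-hydroxy-4-{(Z)-2-[(4-methoxybenzyl)oxy]ethenyl}-2-methyl-5-(prop-1-en-2-yl)cyclohex-2-en-1-yl pivalate | CC1=C[C@@](O)(/C=C\OCc2ccc(OC)cc2)[C@@H](C[C@@H]1OC(=O)C(C)(C)C)C(C)=C | intermediate
11 | (1S,6S)-1-{(Z)-2-[(4-methoxybenzyl)oxy]ethenyl}-3-methyl-6-(prop-1-en-2-yl)cyclohexa-2,4-dien-1-ol | CC1=C[C@@](O)(/C=C\OCc2ccc(OC)cc2)[C@@H](C=C1)C(C)=C | intermediate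
12 | potassium alkoxide of 11 (not isolated) | CC1=C[C@@]([O-])(/C=C\OCc2ccc(OC)cc2)[C@@H](C=C1)C(C)=C.[K+] | intermediate
13 | ring-expanded potassium enolate: ten-membered ring, C6–O−, C6=C7, (8R)-OPMB, 1(10)E,2Z,4Z (not isolated) | [K+].[O-]/C1=C\[C@H](OCc2ccc(OC)cc2)C\C(C)=C\C=C/C(C)=C\1 | intermediate
14 | (2Z,4Z,6E,9R,10R)-9-[(4-methoxybenzyl)oxy]-10-(2-methoxy-2-oxoethyl)-3,7-dimethylcyclodeca-2,4,6-trien-1-one (germacrane: 6-ketone, 7R, 8R) | O=C1/C=C(C)\C=C/C=C(C)/C[C@@H](OCc2ccc(OC)cc2)[C@H]1CC(=O)OC | intermediate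
15 | (2Z,4Z,6E,9R,10R)-9-hydroxy-10-(2-methoxy-2-oxoethyl)-3,7-dimethylcyclodeca-2,4,6-trien-1-one | O=C1/C=C(C)\C=C/C=C(C)/C[C@@H](O)[C@H]1CC(=O)OC | intermediate
16 | (E)-2-methylbut-2-en-1-ol (tiglyl alcohol) | C/C=C(\C)CO | starting material
17 | [(2R,3R)-2,3-dimethyloxiran-2-yl]methanol | OC[C@@]1(C)O[C@@H]1C | intermediate
18 | (2S,3R)-2,3-dimethyloxirane-2-carbaldehyde | O=C[C@@]1(C)O[C@@H]1C | intermediate
19 | hydroxy ester: methyl ester of the (6R,7S,8R)-6-hydroxy-8-[(2S,3R)-2,3-dimethyloxirane-2-carbonyloxy]-1(10)E,2Z,4Z-triene seco acid (not isolated) | O[C@@H]1/C=C(C)\C=C/C=C(C)/C[C@@H](OC(=O)[C@@]2(C)O[C@@H]2C)[C@H]1CC(=O)OC | intermediate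
20 | (6R,7R,8R)-8-[(2S,3R)-2,3-dimethyloxirane-2-carbonyloxy]germacra-1(10)E,2Z,4Z-trien-12,6-olide | C1C(=O)O[C@@H]2/C=C(C)\C=C/C=C(C)/C[C@@H](OC(=O)[C@@]3(C)O[C@@H]3C)[C@@H]12 | intermediate
21 | Mannich base: 13-(dimethylamino) derivative of 20, C11 epimers (not isolated) | CN(C)CC1C(=O)O[C@@H]2/C=C(C)\C=C/C=C(C)/C[C@@H](OC(=O)[C@@]3(C)O[C@@H]3C)[C@@H]12 | intermediate
22 | trimethylammonium iodide of 21 (not isolated) | C[N+](C)(C)CC1C(=O)O[C@@H]2/C=C(C)\C=C/C=C(C)/C[C@@H](OC(=O)[C@@]3(C)O[C@@H]3C)[C@@H]12.[I-] | intermediate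
23 | (6R,7R,8R)-8-[(2S,3R)-2,3-dimethyloxirane-2-carbonyloxy]germacra-1(10)E,2Z,4Z,11(13)-tetraen-12,6-olide | C=C1C(=O)O[C@@H]2/C=C(C)\C=C/C=C(C)/C[C@@H](OC(=O)[C@@]3(C)O[C@@H]3C)[C@@H]12 | intermediate
24 | (1R,6R,7R,8R,10R)-1,10-epoxy-8-[(2S,3R)-2,3-dimethyloxirane-2-carbonyloxy]germacra-2Z,4Z,11(13)-trien-12,6-olide | C=C1C(=O)O[C@@H]2/C=C(C)\C=C/[C@H]3O[C@]3(C)C[C@@H](OC(=O)[C@@]3(C)O[C@@H]3C)[C@@H]12 | target

**Totals**

Total step count: 14. Longest linear sequence: 10 steps (1, 2, 3, 6, 7, 8, 9, 12, 13, 14).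

**Three steps most likely to fail**

Step 8. What may go wrong: partition of the alkoxide into boat-type shifts through the ring diene, loss of the C8 alkoxy group from the enolate by β-elimination, or alkylation on the wrong face of C7. The fallback separates ring expansion from C7 alkylation. It sets out from 11 and returns at 15. The rearrangement alone is run with KH and 18-crown-6 in THF at 0 °C and enolate 13 is protonated at −78 °C, which should give (2Z,4Z,6E,9R)-9-[(4-methoxybenzyl)oxy]-3,7-dimethylcyclodeca-2,4,6-trien-1-one F1. Buffered DDQ then gives (2Z,4Z,6E,9R)-9-hydroxy-3,7-dimethylcyclodeca-2,4,6-trien-1-one F2. Double deprotonation of F2 (LDA, 2.2 equiv, THF, −78 °C) and methyl bromoacetate install the C7 arm on the lithium-chelated alkoxide–enolate anti to C9 (Fráter–Seebach-type alkylation), which should give 15.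

Step 12. What may go wrong: consumption of the epoxy aldehyde by SmI2, acyl migration between O8 and O6, or closure of the ester arm onto O8 before the hydride transfer. The fallback sets out from 15 and returns at 20. Hydroxyl-directed reduction with Me4NBH(OAc)3 in MeCN/AcOH at −30 °C should give the 1,3-anti diol ester, methyl 2-[(6R,8R)-6,8-dihydroxy-1(10)E,2Z,4Z-trien-7-yl]acetate F3. F3 should close onto O6 to the trans-fused (6R,7R,8R)-8-hydroxygermacra-1(10)E,2Z,4Z-trien-12,6-olide F4. Aldehyde 18 is oxidised (NaClO2, NaH2PO4, 2-methylbut-2-ene) to (2S,3R)-2,3-dimethyloxirane-2-carboxylic acid F5. Yamaguchi esterification of F4 with F5 (2,4,6-trichlorobenzoyl chloride, Et3N, DMAP, toluene) gives 20.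

Step 14. What may go wrong: poor facial or site selectivity of the epoxidation in the flexible triene, or attack of the basic oxidant on the methylene lactone. The fallback uses substrate direction at an earlier stage. It sets out from 15 and returns at 24. With VO(acac)2 and t-BuOOH in CH2Cl2 at 0 °C the homoallylic C8–OH should deliver oxygen to C1=C10 only, since the other two ring alkenes are deactivated as a dienone, giving the (1R,10R)-1,10-epoxide of 15, F6. The conditions of step 12 then give the epoxy hydroxy ester F7 (not isolated) and the (1R,10R)-1,10-epoxide of lactone 20, F8. The conditions of step 13 give the epoxy Mannich base F9, its trimethylammonium iodide F10, and then 24.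

**Further compounds**

F1 | step 8 | (2Z,4Z,6E,9R)-9-[(4-methoxybenzyl)oxy]-3,7-dimethylcyclodeca-2,4,6-trien-1-one | O=C1/C=C(C)\C=C/C=C(C)/C[C@@H](OCc2ccc(OC)cc2)C1
F2 | step 8 | (2Z,4Z,6E,9R)-9-hydroxy-3,7-dimethylcyclodeca-2,4,6-trien-1-one | O=C1/C=C(C)\C=C/C=C(C)/C[C@@H](O)C1
F3 | step 12 | 1,3-anti diol ester, methyl 2-[(6R,8R)-6,8-dihydroxy-1(10)E,2Z,4Z-trien-7-yl]acetate | O[C@@H]1/C=C(C)\C=C/C=C(C)/C[C@@H](O)[C@H]1CC(=O)OC
F4 | step 12 | (6R,7R,8R)-8-hydroxygermacra-1(10)E,2Z,4Z-trien-12,6-olide | C1C(=O)O[C@@H]2/C=C(C)\C=C/C=C(C)/C[C@@H](O)[C@@H]12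
F5 | step 12 | (2S,3R)-2,3-dimethyloxirane-2-carboxylic acid | OC(=O)[C@@]1(C)O[C@@H]1C
F6 | step 14 | (1R,10R)-1,10-epoxide of 15 | O=C1/C=C(C)\C=C/[C@H]2O[C@]2(C)C[C@@H](O)[C@H]1CC(=O)OC
F7 | step 14 | (1R,10R)-1,10-epoxide of hydroxy ester 19 | O[C@@H]1/C=C(C)\C=C/[C@H]2O[C@]2(C)C[C@@H](OC(=O)[C@@]3(C)O[C@@H]3C)[C@H]1CC(=O)OC
F8 | step 14 | (1R,10R)-1,10-epoxide of lactone 20 | C1C(=O)O[C@@H]2/C=C(C)\C=C/[C@H]3O[C@]3(C)C[C@@H](OC(=O)[C@@]3(C)O[C@@H]3C)[C@@H]12
F9 | step 14 | Mannich base of F8 (C11 epimers) | CN(C)CC1C(=O)O[C@@H]2/C=C(C)\C=C/[C@H]3O[C@]3(C)C[C@@H](OC(=O)[C@@]3(C)O[C@@H]3C)[C@@H]12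
F10 | step 14 | trimethylammonium iodide of F9 | C[N+](C)(C)CC1C(=O)O[C@@H]2/C=C(C)\C=C/[C@H]3O[C@]3(C)C[C@@H](OC(=O)[C@@]3(C)O[C@@H]3C)[C@@H]12.[I-]
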